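**Plan**

Numbering is that of the elemane skeleton: C10 is the quaternary carbon (C14 methyl, C1=C2 vinyl), C8 bears the angelate, C7 and C6 carry the lactone (C11=C13, C12) and C5 carries the acrylic acid unit (C4=C3, C15).
Retrosynthesis cuts the C8 ester bond, the C15 oxidation and the C11=C13 methylene first, then the O6–C12 lactone bond, then the ring bond C5–C6 (carbonyl-ene), then C7–C8 (aldol) and last C10–C5 (allylic alkenylation).
The enabling feature is ring carbon C6 (oxygen) next to C5 (2-propenyl unit), trans to each other on the cyclohexane: a 2-isopropenylcyclohexanol, which is what an aldehyde gives when it closes onto a 2-methylprop-1-enyl group.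
Forward, the chain C6–C7–C8–C9–C10–C5 is assembled open (alkenylation, then aldol), the cyclohexane ring closes in the ene step, the γ-lactone ring follows, and the three oxidised appendages are finished last.
Stereochemistry: C10 from a copper–carbene-catalysed enantioselective SN2' alkenylation, C7 and C8 from an Evans syn aldol with the (R)-benzyloxazolidinone, C5 and C6 from the chair transition state of the ene closure, the (Z)-ester from angelic acid.

Key step: step 11

Assumption: the sense of induction of the copper–carbene catalyst on phosphate 5 is not derived here; the antipode of the imidazolinium salt that delivers (S)-7 is taken to be the one used.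

**Route**

Step 1
Reactants: 1 tert-butyl(but-3-yn-1-yloxy)dimethylsilane
Product: 4 (E)-5-[(tert-butyldimethylsilyl)oxy]-3-methylpent-2-en-1-ol, via alkenylalane 2 (not isolated), via lithium alanate 3 (not isolated)
Conditions: AlMe3, Cp2ZrCl2 (cat.), CH2Cl2, 0 °C to rt; volatiles removed; n-BuLi, hexane/THF, −78 °C; (CH2O)n, rt; H2O
Reagents that add atoms: trimethylaluminium, C[Al](C)C; formaldehyde (from paraformaldehyde), C=O
Why: Negishi zirconium-catalysed carboalumination adds methyl and aluminium syn across the terminal alkyne with aluminium on the terminal carbon, and the derived alanate is hydroxymethylated by formaldehyde with retention, which fixes the (E)-trisubstituted alkene.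

Step 2
Reactants: 4 (E)-5-[(tert-butyldimethylsilyl)oxy]-3-methylpent-2-en-1-ol
Product: 5 (E)-5-[(tert-butyldimethylsilyl)oxy]-3-methylpent-2-en-1-yl diethyl phosphate
Conditions: ClP(O)(OEt)2, Et3N, DMAP (cat.), CH2Cl2, 0 °C
Reagents that add atoms: diethyl chlorophosphate, CCOP(=O)(Cl)OCC
Why: Phosphorylation of a primary allylic alcohol with a chlorophosphate is routine and supplies the leaving group needed for copper-catalysed allylic substitution.

Step 3
Reactants: 5 (E)-5-[(tert-butyldimethylsilyl)oxy]-3-methylpent-2-en-1-yl diethyl phosphate; 6 4,4,5,5-tetramethyl-2-(2-methylprop-1-en-1-yl)-1,3,2-dioxaborolane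
Product: 7 tert-butyl{[(3S)-3-ethenyl-3,5-dimethylhex-4-en-1-yl]oxy}dimethylsilane
Conditions: CuCl (5 mol %), enantiopure sulfonate-bearing imidazolinium salt (carbene precursor, 5.5 mol %), NaOMe, THF, rt
Reagents that add atoms: none
Why: In this copper–N-heterocyclic-carbene-catalysed enantioselective allylic substitution, methoxide-promoted boron-to-copper transfer gives an alkenylcopper that attacks the γ-carbon (C10) in SN2' fashion, the chiral carbene differentiating the faces of the (E)-trisubstituted alkene so that the quaternary centre C10 should form as (S) while the vinyl group C1=C2 is released.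

Step 4
Reactants: 7 tert-butyl{[(3S)-3-ethenyl-3,5-dimethylhex-4-en-1-yl]oxy}dimethylsilane
Product: 8 (3S)-3-ethenyl-3,5-dimethylhex-4-en-1-ol
Conditions: Bu4NF, THF, 0 °C to rt
Reagents that add atoms: none
Why: Fluoride-induced desilylation of a primary silyl ether; nothing else in the molecule is fluoride-sensitive.

Step 5
Reactants: 8 (3S)-3-ethenyl-3,5-dimethylhex-4-en-1-ol
Product: 9 (3S)-3-ethenyl-3,5-dimethylhex-4-enal
Conditions: Dess–Martin periodinane, CH2Cl2, 0 °C to rt
Reagents that add atoms: none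
Why: Dess–Martin oxidation of a primary alcohol stops at the aldehyde, which has no α-stereocentre and a quaternary β-carbon that cannot epimerise.

Step 6
Reactants: 10 4-tert-butoxy-4-oxobutanoic acid; 11 (4R)-4-benzyl-1,3-oxazolidin-2-one
Product: 13 tert-butyl 4-[(4R)-4-benzyl-2-oxo-1,3-oxazolidin-3-yl]-4-oxobutanoate, via pivalic mixed anhydride 12 (not isolated)
Conditions: t-BuCOCl, Et3N, THF, −20 °C; then 11, LiCl, −20 °C to rt
Reagents that add atoms: none
Why: N-Acylation of the oxazolidinone through the pivalic mixed anhydride with LiCl activation, the nitrogen attacking the less hindered succinyl carbonyl.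

Step 7
Reactants: 13 tert-butyl 4-[(4R)-4-benzyl-2-oxo-1,3-oxazolidin-3-yl]-4-oxobutanoate; 9 (3S)-3-ethenyl-3,5-dimethylhex-4-enal
Product: 15 tert-butyl (3R,4S,6S)-3-{[(4R)-4-benzyl-2-oxo-1,3-oxazolidin-3-yl]carbonyl}-6-ethenyl-4-hydroxy-6,8-dimethylnon-7-enoate, via boron enolate 14 (not isolated)
Conditions: Bu2BOTf, i-Pr2NEt, CH2Cl2, −78 to 0 °C; 9, −78 to 0 °C; pH 7 buffer, MeOH, H2O2, 0 °C
Reagents that add atoms: none
Why: In this Evans syn aldol reaction the imide (not the tert-butyl ester) is enolised to the (Z)-boron enolate, which reacts through a Zimmerman–Traxler chair on the face away from the benzyl group of the (R)-auxiliary and thereby sets C7 (R) and C8 (S) together, the remote C10 centre exerting no significant bias.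

Step 8
Reactants: 15 tert-butyl (3R,4S,6S)-3-{[(4R)-4-benzyl-2-oxo-1,3-oxazolidin-3-yl]carbonyl}-6-ethenyl-4-hydroxy-6,8-dimethylnon-7-enoate
Product: 16 tert-butyl (3R,4S,6S)-3-{[(4R)-4-benzyl-2-oxo-1,3-oxazolidin-3-yl]carbonyl}-4-[(tert-butyldimethylsilyl)oxy]-6-ethenyl-6,8-dimethylnon-7-enoate
Conditions: TBSOTf, 2,6-lutidine, CH2Cl2, −78 to 0 °C
Reagents that add atoms: tert-butyldimethylsilyl trifluoromethanesulfonate, CC(C)(C)[Si](C)(C)OS(=O)(=O)C(F)(F)F
Why: Silylation of a hindered secondary alcohol with a silyl triflate and a hindered base, kept cold to spare the tert-butyl ester.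

Step 9
Reactants: 16 tert-butyl (3R,4S,6S)-3-{[(4R)-4-benzyl-2-oxo-1,3-oxazolidin-3-yl]carbonyl}-4-[(tert-butyldimethylsilyl)oxy]-6-ethenyl-6,8-dimethylnon-7-enoate
Product: 17 tert-butyl (3S,4S,6S)-4-[(tert-butyldimethylsilyl)oxy]-6-ethenyl-3-(hydroxymethyl)-6,8-dimethylnon-7-enoate
Conditions: LiBH4, MeOH (1 equiv), THF, 0 °C
Reagents that add atoms: none
Why: Reductive removal of the Evans auxiliary with LiBH4, which reduces the activated imide carbonyl far faster than a tert-butyl ester (the descriptor at C7 changes only through ligand priorities).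

Step 10
Reactants: 17 tert-butyl (3S,4S,6S)-4-[(tert-butyldimethylsilyl)oxy]-6-ethenyl-3-(hydroxymethyl)-6,8-dimethylnon-7-enoate
Product: 18 tert-butyl (3R,4S,6S)-4-[(tert-butyldimethylsilyl)oxy]-6-ethenyl-3-formyl-6,8-dimethylnon-7-enoate
Conditions: Dess–Martin periodinane, pyridine, CH2Cl2, 0 °C
Reagents that add atoms: none
Why: Buffered Dess–Martin oxidation gives the α-branched β-silyloxy aldehyde without epimerisation at C7 or elimination, and the aldehyde is to be used at once.

Step 11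
Reactants: 18 tert-butyl (3R,4S,6S)-4-[(tert-butyldimethylsilyl)oxy]-6-ethenyl-3-formyl-6,8-dimethylnon-7-enoate
Product: 19 tert-butyl 2-[(1S,2R,3S,4S,6S)-6-[(tert-butyldimethylsilyl)oxy]-4-ethenyl-2-hydroxy-4-methyl-3-(prop-1-en-2-yl)cyclohexyl]acetate
Conditions: Me2AlCl (1.5 equiv), CH2Cl2, −78 to −20 °C; H2O
Reagents that add atoms: none
Why: Me2AlCl binds the C6 aldehyde oxygen, the trisubstituted alkene attacks the carbonyl carbon through C5 while a hydrogen of a C4 methyl group passes to oxygen in a six-membered ene transition state, so that the C5–C6 bond and the C4=C3 methylene arise in one event and the product is held as an aluminium alkoxide with loss of methane, which keeps the medium free of protic acid. The closest known reaction is the Lewis-acid-promoted type 1 intramolecular carbonyl-ene cyclisation of citronellal to isopulegol. The cyclohexane ring closes in a 6-exo-trig mode at the carbonyl carbon (carbonyl oxygen and alkene carbon C4 both stay outside the ring) through a chair. C6 is set by the equatorial position of the aluminium-bound oxygen in that chair, an axial oxygen being in 1,3-diaxial conflict with the axial C10 methyl, and C5 is set by the equatorial position of the reacting propenyl unit, which is fixed relative to C10 because the chair that keeps the C7 acetate arm and the C8 silyloxy group equatorial places the C10 methyl axial and the vinyl group equatorial. The step needs site selectivity between the two alkenes and trans selectivity for the C5/C6 pair: the vinyl group has no allylic hydrogen and could react only through a primary or secondary cation, and the preset centres C7, C8 and C10 select a single chair. Low temperature and a proton-scavenging Lewis acid protect the C7 centre next to the aldehyde and the β-silyloxy group.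

Step 12
Reactants: 19 tert-butyl 2-[(1S,2R,3S,4S,6S)-6-[(tert-butyldimethylsilyl)oxy]-4-ethenyl-2-hydroxy-4-methyl-3-(prop-1-en-2-yl)cyclohexyl]acetate
Product: 20 (3aS,4S,6S,7S,7aR)-4-[(tert-butyldimethylsilyl)oxy]-6-ethenyl-6-methyl-7-(prop-1-en-2-yl)hexahydro-1-benzofuran-2(3H)-one (trans-fused)
Conditions: KOt-Bu (0.2 equiv), THF, 0 °C to rt
Reagents that add atoms: none
Why: Base-catalysed transesterification (lactonisation) in which the C6 alkoxide closes the γ-lactone ring on the ester carbonyl with loss of tert-butoxide, the trans fusion following from the trans-diequatorial C6 oxygen and C7 acetate arm, while the diequatorial C6 and C8 oxygens are too far apart for silyl transfer.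

Step 13
Reactants: 20 (3aS,4S,6S,7S,7aR)-4-[(tert-butyldimethylsilyl)oxy]-6-ethenyl-6-methyl-7-(prop-1-en-2-yl)hexahydro-1-benzofuran-2(3H)-one
Product: 22 (3aS,4S,6S,7S,7aR)-4-[(tert-butyldimethylsilyl)oxy]-3-[(dimethylamino)methyl]-6-ethenyl-6-methyl-7-(prop-1-en-2-yl)hexahydro-1-benzofuran-2(3H)-one (C11 epimers), via lithium enolate 21 (not isolated)
Conditions: LiN(SiMe3)2, THF, −78 °C; CH2=NMe2 iodide (Eschenmoser's salt), −78 °C to rt
Reagents that add atoms: N,N-dimethylmethyleneiminium iodide, C=[N+](C)C.[I-]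
Why: Mannich reaction of the lactone lithium enolate with Eschenmoser's salt; C11 is the only enolisable position and its configuration is lost in the next step.

Step 14
Reactants: 22 (3aS,4S,6S,7S,7aR)-4-[(tert-butyldimethylsilyl)oxy]-3-[(dimethylamino)methyl]-6-ethenyl-6-methyl-7-(prop-1-en-2-yl)hexahydro-1-benzofuran-2(3H)-one
Product: 24 (3aS,4S,6S,7S,7aR)-4-[(tert-butyldimethylsilyl)oxy]-6-ethenyl-6-methyl-3-methylidene-7-(prop-1-en-2-yl)hexahydro-1-benzofuran-2(3H)-one, via ammonium iodide 23 (not isolated)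
Conditions: MeI, MeOH, rt; then NaHCO3 (aq), CH2Cl2, rt
Reagents that add atoms: none
Why: Exhaustive N-methylation followed by base-induced Hofmann-type (E1cB) elimination of trimethylamine gives the exocyclic α-methylene lactone.

Step 15
Reactants: 24 (3aS,4S,6S,7S,7aR)-4-[(tert-butyldimethylsilyl)oxy]-6-ethenyl-6-methyl-3-methylidene-7-(prop-1-en-2-yl)hexahydro-1-benzofuran-2(3H)-one
Product: 25 (3aS,4S,6S,7R,7aR)-4-[(tert-butyldimethylsilyl)oxy]-6-ethenyl-7-(3-hydroxyprop-1-en-2-yl)-6-methyl-3-methylidenehexahydro-1-benzofuran-2(3H)-one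
Conditions: SeO2 (0.3 equiv), t-BuOOH, CH2Cl2, rt
Reagents that add atoms: selenium dioxide, O=[Se]=O; tert-butyl hydroperoxide (terminal oxidant), CC(C)(C)OO
Why: SeO2 allylic oxidation (ene reaction, then [2,3]-sigmatropic shift) should select the electron-rich 1,1-disubstituted C4=C3 alkene and its C15 methyl, because the vinyl group has no allylic hydrogen, the methylene lactone is electron-poor and the C5 methine is shielded by the quaternary C10.

Step 16
Reactants: 25 (3aS,4S,6S,7R,7aR)-4-[(tert-butyldimethylsilyl)oxy]-6-ethenyl-7-(3-hydroxyprop-1-en-2-yl)-6-methyl-3-methylidenehexahydro-1-benzofuran-2(3H)-one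
Product: 26 2-[(3aS,4S,6S,7R,7aR)-4-[(tert-butyldimethylsilyl)oxy]-6-ethenyl-6-methyl-3-methylidene-2-oxooctahydro-1-benzofuran-7-yl]prop-2-enal
Conditions: Dess–Martin periodinane, CH2Cl2, 0 °C to rt
Reagents that add atoms: none
Why: Dess–Martin oxidation of the primary allylic alcohol gives the 2-substituted acrolein; any enal already formed in step 15 is this same compound and is carried along.

Step 17
Reactants: 26 2-[(3aS,4S,6S,7R,7aR)-4-[(tert-butyldimethylsilyl)oxy]-6-ethenyl-6-methyl-3-methylidene-2-oxooctahydro-1-benzofuran-7-yl]prop-2-enal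
Product: 27 2-[(3aR,4S,6S,7R,7aR)-6-ethenyl-4-hydroxy-6-methyl-3-methylidene-2-oxooctahydro-1-benzofuran-7-yl]prop-2-enal
Conditions: HF·pyridine, THF/pyridine, 0 °C to rt
Reagents that add atoms: none
Why: Acidic fluoride desilylation frees the C8 hydroxyl without the basicity that could trigger conjugate addition to the enal or the methylene lactone, or deconjugation through the C5 hydrogen.

Step 18
Reactants: 27 2-[(3aR,4S,6S,7R,7aR)-6-ethenyl-4-hydroxy-6-methyl-3-methylidene-2-oxooctahydro-1-benzofuran-7-yl]prop-2-enal; 28 angelic acid, (2Z)-2-methylbut-2-enoic acid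
Product: 30 (3aR,4S,6S,7R,7aR)-6-ethenyl-6-methyl-3-methylidene-2-oxo-7-(3-oxoprop-1-en-2-yl)octahydro-1-benzofuran-4-yl (2Z)-2-methylbut-2-enoate, via angelic mixed anhydride 29 (not isolated)
Conditions: 28, 2,4,6-trichlorobenzoyl chloride, Et3N (1 equiv to acid chloride), toluene, rt; filtration; then 27, toluene, 80 °C
Reagents that add atoms: none
Why: Yamaguchi-type esterification through the 2,4,6-trichlorobenzoic mixed anhydride, run without a nucleophilic amine catalyst and without free amine, is the established way to acylate hindered secondary alcohols with angelic acid while keeping the (Z)-geometry.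

Step 19
Reactants: 30 (3aR,4S,6S,7R,7aR)-6-ethenyl-6-methyl-3-methylidene-2-oxo-7-(3-oxoprop-1-en-2-yl)octahydro-1-benzofuran-4-yl (2Z)-2-methylbut-2-enoate
Product: 31 2-[(3aR,4S,6S,7R,7aR)-6-ethenyl-6-methyl-4-{[(2Z)-2-methylbut-2-enoyl]oxy}-3-methylidene-2-oxooctahydro-1-benzofuran-7-yl]prop-2-enoic acid (CNP0256928.3)
Conditions: NaClO2, NaH2PO4, 2-methylbut-2-ene, t-BuOH/H2O, 0 °C to rt
Reagents that add atoms: sodium chlorite, [Na+].[O-]Cl=O
Why: Pinnick oxidation converts the enal chemoselectively into the acrylic acid with 2-methylbut-2-ene as hypochlorite scavenger, leaving the alkenes, the lactone and the angelate untouched.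

**Compound list**

1 | tert-butyl(but-3-yn-1-yloxy)dimethylsilane | C#CCCO[Si](C)(C)C(C)(C)C | starting material
2 | (E)-{4-[(tert-butyldimethylsilyl)oxy]-2-methylbut-1-en-1-yl}dimethylaluminium | C[Al](C)/C=C(\C)CCO[Si](C)(C)C(C)(C)C | intermediate
3 | lithium butyl{(E)-4-[(tert-butyldimethylsilyl)oxy]-2-methylbut-1-en-1-yl}dimethylaluminate | [Li+].CCCC[Al-](C)(C)/C=C(\C)CCO[Si](C)(C)C(C)(C)C | intermediate
4 | (E)-5-[(tert-butyldimethylsilyl)oxy]-3-methylpent-2-en-1-ol | C/C(=C\CO)CCO[Si](C)(C)C(C)(C)C | intermediate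
5 | (E)-5-[(tert-butyldimethylsilyl)oxy]-3-methylpent-2-en-1-yl diethyl phosphate | CCOP(=O)(OCC)OC/C=C(\C)CCO[Si](C)(C)C(C)(C)C | intermediate
6 | 4,4,5,5-tetramethyl-2-(2-methylprop-1-en-1-yl)-1,3,2-dioxaborolane | CC(C)=CB1OC(C)(C)C(C)(C)O1 | starting material
7 | tert-butyl{[(3S)-3-ethenyl-3,5-dimethylhex-4-en-1-yl]oxy}dimethylsilane | C=C[C@@](C)(C=C(C)C)CCO[Si](C)(C)C(C)(C)C | intermediate
8 | (3S)-3-ethenyl-3,5-dimethylhex-4-en-1-ol | C=C[C@@](C)(C=C(C)C)CCO | intermediate
9 | (3S)-3-ethenyl-3,5-dimethylhex-4-enal | C=C[C@@](C)(C=C(C)C)CC=O | intermediate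
10 | 4-tert-butoxy-4-oxobutanoic acid (mono-tert-butyl succinate) | CC(C)(C)OC(=O)CCC(=O)O | starting material
11 | (4R)-4-benzyl-1,3-oxazolidin-2-one | O=C1N[C@H](Cc2ccccc2)CO1 | starting material
12 | 4-tert-butoxy-4-oxobutanoic pivalic anhydride | CC(C)(C)OC(=O)CCC(=O)OC(=O)C(C)(C)C | intermediate
13 | tert-butyl 4-[(4R)-4-benzyl-2-oxo-1,3-oxazolidin-3-yl]-4-oxobutanoate | CC(C)(C)OC(=O)CCC(=O)N1C(=O)OC[C@H]1Cc1ccccc1 | intermediate
14 | (Z)-dibutylboron enolate of 13 | CCCCB(CCCC)O/C(=C\CC(=O)OC(C)(C)C)N1C(=O)OC[C@H]1Cc1ccccc1 | intermediate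
15 | tert-butyl (3R,4S,6S)-3-{[(4R)-4-benzyl-2-oxo-1,3-oxazolidin-3-yl]carbonyl}-6-ethenyl-4-hydroxy-6,8-dimethylnon-7-enoate | C=C[C@@](C)(C=C(C)C)C[C@H](O)[C@H](C(=O)N1C(=O)OC[C@H]1Cc1ccccc1)CC(=O)OC(C)(C)C | intermediate
16 | tert-butyl (3R,4S,6S)-3-{[(4R)-4-benzyl-2-oxo-1,3-oxazolidin-3-yl]carbonyl}-4-[(tert-butyldimethylsilyl)oxy]-6-ethenyl-6,8-dimethylnon-7-enoate | C=C[C@@](C)(C=C(C)C)C[C@H](O[Si](C)(C)C(C)(C)C)[C@H](C(=O)N1C(=O)OC[C@H]1Cc1ccccc1)CC(=O)OC(C)(C)C | intermediate
17 | tert-butyl (3S,4S,6S)-4-[(tert-butyldimethylsilyl)oxy]-6-ethenyl-3-(hydroxymethyl)-6,8-dimethylnon-7-enoate | C=C[C@@](C)(C=C(C)C)C[C@H](O[Si](C)(C)C(C)(C)C)[C@H](CO)CC(=O)OC(C)(C)C | intermediate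
18 | tert-butyl (3R,4S,6S)-4-[(tert-butyldimethylsilyl)oxy]-6-ethenyl-3-formyl-6,8-dimethylnon-7-enoate | C=C[C@@](C)(C=C(C)C)C[C@H](O[Si](C)(C)C(C)(C)C)[C@H](C=O)CC(=O)OC(C)(C)C | intermediate
19 | tert-butyl 2-[(1S,2R,3S,4S,6S)-6-[(tert-butyldimethylsilyl)oxy]-4-ethenyl-2-hydroxy-4-methyl-3-(prop-1-en-2-yl)cyclohexyl]acetate | C=C[C@]1(C)C[C@H](O[Si](C)(C)C(C)(C)C)[C@@H](CC(=O)OC(C)(C)C)[C@H](O)[C@H]1C(C)=C | intermediate
20 | (3aS,4S,6S,7S,7aR)-4-[(tert-butyldimethylsilyl)oxy]-6-ethenyl-6-methyl-7-(prop-1-en-2-yl)hexahydro-1-benzofuran-2(3H)-one | C=C[C@]1(C)C[C@H](O[Si](C)(C)C(C)(C)C)[C@H]2CC(=O)O[C@@H]2[C@H]1C(C)=C | intermediate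
21 | lithium enolate of 20 | C=C[C@]1(C)C[C@H](O[Si](C)(C)C(C)(C)C)[C@H]2C=C([O-])O[C@@H]2[C@H]1C(C)=C.[Li+] | intermediate
22 | (3aS,4S,6S,7S,7aR)-4-[(tert-butyldimethylsilyl)oxy]-3-[(dimethylamino)methyl]-6-ethenyl-6-methyl-7-(prop-1-en-2-yl)hexahydro-1-benzofuran-2(3H)-one (C11 epimers) | C=C[C@]1(C)C[C@H](O[Si](C)(C)C(C)(C)C)[C@H]2C(CN(C)C)C(=O)O[C@@H]2[C@H]1C(C)=C | intermediate
23 | trimethylammonium iodide of 22 | C=C[C@]1(C)C[C@H](O[Si](C)(C)C(C)(C)C)[C@H]2C(C[N+](C)(C)C)C(=O)O[C@@H]2[C@H]1C(C)=C.[I-] | intermediate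
24 | (3aS,4S,6S,7S,7aR)-4-[(tert-butyldimethylsilyl)oxy]-6-ethenyl-6-methyl-3-methylidene-7-(prop-1-en-2-yl)hexahydro-1-benzofuran-2(3H)-one | C=C[C@]1(C)C[C@H](O[Si](C)(C)C(C)(C)C)[C@H]2C(=C)C(=O)O[C@@H]2[C@H]1C(C)=C | intermediate
25 | (3aS,4S,6S,7R,7aR)-4-[(tert-butyldimethylsilyl)oxy]-6-ethenyl-7-(3-hydroxyprop-1-en-2-yl)-6-methyl-3-methylidenehexahydro-1-benzofuran-2(3H)-one | C=C[C@]1(C)C[C@H](O[Si](C)(C)C(C)(C)C)[C@H]2C(=C)C(=O)O[C@@H]2[C@H]1C(=C)CO | intermediate
26 | 2-[(3aS,4S,6S,7R,7aR)-4-[(tert-butyldimethylsilyl)oxy]-6-ethenyl-6-methyl-3-methylidene-2-oxooctahydro-1-benzofuran-7-yl]prop-2-enal | C=C[C@]1(C)C[C@H](O[Si](C)(C)C(C)(C)C)[C@H]2C(=C)C(=O)O[C@@H]2[C@H]1C(=C)C=O | intermediate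
27 | 2-[(3aR,4S,6S,7R,7aR)-6-ethenyl-4-hydroxy-6-methyl-3-methylidene-2-oxooctahydro-1-benzofuran-7-yl]prop-2-enal | C=C[C@]1(C)C[C@H](O)[C@H]2C(=C)C(=O)O[C@@H]2[C@H]1C(=C)C=O | intermediate
28 | angelic acid, (2Z)-2-methylbut-2-enoic acid | C/C=C(/C)C(=O)O | starting material
29 | (2Z)-2-methylbut-2-enoic 2,4,6-trichlorobenzoic anhydride | C/C=C(/C)C(=O)OC(=O)c1c(Cl)cc(Cl)cc1Cl | intermediate
30 | (3aR,4S,6S,7R,7aR)-6-ethenyl-6-methyl-3-methylidene-2-oxo-7-(3-oxoprop-1-en-2-yl)octahydro-1-benzofuran-4-yl (2Z)-2-methylbut-2-enoate | C=C[C@]1(C)C[C@H](OC(=O)/C(C)=C\C)[C@H]2C(=C)C(=O)O[C@@H]2[C@H]1C(=C)C=O | intermediate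
31 | 2-[(3aR,4S,6S,7R,7aR)-6-ethenyl-6-methyl-4-{[(2Z)-2-methylbut-2-enoyl]oxy}-3-methylidene-2-oxooctahydro-1-benzofuran-7-yl]prop-2-enoic acid (CNP0256928.3) | C=C[C@]1(C)C[C@H](OC(=O)/C(C)=C\C)[C@H]2C(=C)C(=O)O[C@@H]2[C@H]1C(=C)C(=O)O | target

**Step count and risks**

Total step count: 19. Longest linear sequence: 18 steps (steps 1–5 and 7–19; step 6 is a one-step side branch).

Steps most likely to fail:

Step 3. Transfer of the trisubstituted alkenyl group from boron to copper may be slow, so that direct SN2 substitution or an uncatalysed background path erodes site selectivity and enantioselectivity at the congested γ-carbon. The fallback sets out from 4 and returns at 7, and makes the quaternary centre by a stereospecific 1,2-shift instead. Sharpless asymmetric epoxidation of 4 (Ti(Oi-Pr)4, L-(+)-diethyl tartrate, t-BuOOH, 4 Å molecular sieves, CH2Cl2, −20 °C) should give [(2S,3S)-3-{2-[(tert-butyldimethylsilyl)oxy]ethyl}-3-methyloxiran-2-yl]methanol F1. Silylation (Et3SiCl, imidazole, CH2Cl2) gives its triethylsilyl ether F2. Methylaluminium bis(4-bromo-2,6-di-tert-butylphenoxide) in CH2Cl2 at −78 °C should then bring about the Maruoka–Yamamoto rearrangement, in which the silyloxymethyl group migrates to the tertiary epoxide carbon anti to the departing oxygen and the epoxide configuration is transferred to the quaternary carbon of (2S)-4-[(tert-butyldimethylsilyl)oxy]-2-methyl-2-{[(triethylsilyl)oxy]methyl}butanal F3. Wittig olefination with Ph3P=CMe2 gives tert-butyl{[(3R)-3,5-dimethyl-3-{[(triethylsilyl)oxy]methyl}hex-4-en-1-yl]oxy}dimethylsilane F4. Selective methanolysis of the triethylsilyl ether (pyridinium p-toluenesulfonate, MeOH, 0 °C) gives (2R)-2-{2-[(tert-butyldimethylsilyl)oxy]ethyl}-2,4-dimethylpent-3-en-1-ol F5. Dess–Martin oxidation gives (2R)-2-{2-[(tert-butyldimethylsilyl)oxy]ethyl}-2,4-dimethylpent-3-enal F6, and methylenation with Ph3P=CH2 returns 7.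

Step 11. Closure at the alkene carbon next to the quaternary C10 may be slow, so that methyl transfer from aluminium to the aldehyde, loss of the β-silyloxy group or epimerisation at C7 overtakes the ene reaction. The fallback sets out from 16 and returns at 19, and forms the same C5–C6 bond by an intramolecular Nozaki–Hiyama allylation under neutral conditions. Ene-type chlorination of the trisubstituted alkene of 16 (Ca(OCl)2, solid CO2, CH2Cl2/H2O, 0 °C) should give the secondary allylic chloride tert-butyl (3R,4S,6S)-3-{[(4R)-4-benzyl-2-oxo-1,3-oxazolidin-3-yl]carbonyl}-4-[(tert-butyldimethylsilyl)oxy]-7-chloro-6-ethenyl-6,8-dimethylnon-8-enoate F7, with the double bond moved to the terminal position (a mixture at the chlorine-bearing carbon is of no consequence). LiBH4 reduction as in step 9 gives tert-butyl (3S,4S,6S)-4-[(tert-butyldimethylsilyl)oxy]-7-chloro-6-ethenyl-3-(hydroxymethyl)-6,8-dimethylnon-8-enoate F8, and Dess–Martin oxidation gives tert-butyl (3R,4S,6S)-4-[(tert-butyldimethylsilyl)oxy]-7-chloro-6-ethenyl-3-formyl-6,8-dimethylnon-8-enoate F9. CrCl2 with catalytic LiI in THF should then generate the allylchromium species, which adds to the aldehyde through its γ-carbon C5 in a chair-like cyclic transition state to give the trans-configured 19.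

Step 15. Hydrogen abstraction may occur at the C5 methine instead of the C15 methyl, or conversion at the hindered alkene may stall and over-oxidation set in. The fallback sets out from 24 and returns at 26. Ene-type chlorination of the isopropenyl group (Ca(OCl)2, solid CO2, CH2Cl2/H2O, 0 °C), which spares the vinyl group and the electron-poor methylene lactone, should give (3aS,4S,6S,7R,7aR)-4-[(tert-butyldimethylsilyl)oxy]-7-(3-chloroprop-1-en-2-yl)-6-ethenyl-6-methyl-3-methylidenehexahydro-1-benzofuran-2(3H)-one F10. A Kornblum-type oxidation of this allylic chloride with 4-methylmorpholine N-oxide (catalytic KI, MeCN, rt) then delivers the enal 26 directly, bypassing 25.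

**Further compounds**

F1 | step 3 | [(2S,3S)-3-{2-[(tert-butyldimethylsilyl)oxy]ethyl}-3-methyloxiran-2-yl]methanol | C[C@@]1(CCO[Si](C)(C)C(C)(C)C)O[C@H]1CO
F2 | step 3 | tert-butyldimethyl(2-{(2S,3S)-2-methyl-3-{[(triethylsilyl)oxy]methyl}oxiran-2-yl}ethoxy)silane | C[C@@]1(CCO[Si](C)(C)C(C)(C)C)O[C@H]1CO[Si](CC)(CC)CC
F3 | step 3 | (2S)-4-[(tert-butyldimethylsilyl)oxy]-2-methyl-2-{[(triethylsilyl)oxy]methyl}butanal | C[C@](C=O)(CCO[Si](C)(C)C(C)(C)C)CO[Si](CC)(CC)CC
F4 | step 3 | tert-butyl{[(3R)-3,5-dimethyl-3-{[(triethylsilyl)oxy]methyl}hex-4-en-1-yl]oxy}dimethylsilane | C[C@](C=C(C)C)(CCO[Si](C)(C)C(C)(C)C)CO[Si](CC)(CC)CC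
F5 | step 3 | (2R)-2-{2-[(tert-butyldimethylsilyl)oxy]ethyl}-2,4-dimethylpent-3-en-1-ol | C[C@](C=C(C)C)(CCO[Si](C)(C)C(C)(C)C)CO
F6 | step 3 | (2R)-2-{2-[(tert-butyldimethylsilyl)oxy]ethyl}-2,4-dimethylpent-3-enal | C[C@](C=C(C)C)(CCO[Si](C)(C)C(C)(C)C)C=O
F7 | step 11 | tert-butyl (3R,4S,6S)-3-{[(4R)-4-benzyl-2-oxo-1,3-oxazolidin-3-yl]carbonyl}-4-[(tert-butyldimethylsilyl)oxy]-7-chloro-6-ethenyl-6,8-dimethylnon-8-enoate | C=C[C@@](C)(C(Cl)C(C)=C)C[C@H](O[Si](C)(C)C(C)(C)C)[C@H](C(=O)N1C(=O)OC[C@H]1Cc1ccccc1)CC(=O)OC(C)(C)C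
F8 | step 11 | tert-butyl (3S,4S,6S)-4-[(tert-butyldimethylsilyl)oxy]-7-chloro-6-ethenyl-3-(hydroxymethyl)-6,8-dimethylnon-8-enoate | C=C[C@@](C)(C(Cl)C(C)=C)C[C@H](O[Si](C)(C)C(C)(C)C)[C@H](CO)CC(=O)OC(C)(C)C
F9 | step 11 | tert-butyl (3R,4S,6S)-4-[(tert-butyldimethylsilyl)oxy]-7-chloro-6-ethenyl-3-formyl-6,8-dimethylnon-8-enoate | C=C[C@@](C)(C(Cl)C(C)=C)C[C@H](O[Si](C)(C)C(C)(C)C)[C@H](C=O)CC(=O)OC(C)(C)C
F10 | step 15 | (3aS,4S,6S,7R,7aR)-4-[(tert-butyldimethylsilyl)oxy]-7-(3-chloroprop-1-en-2-yl)-6-ethenyl-6-methyl-3-methylidenehexahydro-1-benzofuran-2(3H)-one | C=C[C@]1(C)C[C@H](O[Si](C)(C)C(C)(C)C)[C@H]2C(=C)C(=O)O[C@@H]2[C@H]1C(=C)CCl
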